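**Retrosynthetic overview**
1. Target 9 is kaempferol with a 3-hydroxy-3-methylbutyl chain at C6. Rings A, C and B are all bought intact in kaempferol 1, so no ring is formed in the route.
2. Side chain: the C6(sp2)–C(sp) bond is cut by a Sonogashira disconnection to 6-iodide 5 and 2-methylbut-3-yn-2-ol 6. Alkyne saturation and O-debenzylation are merged in the last hydrogenation.
3. Iodide 5 comes from C6-selective iodination of 3, directed by the free, chelated 5-OH.
4. Compound 3 comes from 1 by selective 3,7,4'-tri-O-benzylation, the 5-OH being held back by its hydrogen bond to the C4 carbonyl.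

Assumption: the target has no stereocentre and no stereogenic double bond (it is achiral), so the "single enantiomer" requirement needs no stereocontrol.

**Route**

Step 1
Reactants: 1 kaempferol; 2 benzyl bromide
Product: 3 kaempferol 3,7,4'-tribenzyl ether (5-OH free)
Conditions: BnBr (3.3 equiv), K2CO3 (3.5 equiv), DMF, rt, 16 h
Reagents that add atoms: benzyl bromide, BrCc1ccccc1
Why: Williamson ether synthesis in which the 7-, 4'- and 3-OH groups are benzylated while the 5-OH, hydrogen-bonded to the C4 carbonyl and the least acidic, stays free at this stoichiometry.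

Step 2
Reactants: 3 kaempferol 3,7,4'-tribenzyl ether; 4 benzyltrimethylammonium dichloroiodate
Product: 5 6-iodokaempferol 3,7,4'-tribenzyl ether
Conditions: BnMe3N·ICl2 (1.1 equiv), CaCO3, CH2Cl2/MeOH (5:2), rt
Reagents that add atoms: benzyltrimethylammonium dichloroiodate, C[N+](C)(C)Cc1ccccc1.Cl[I-]Cl
Why: Electrophilic aromatic iodination in which the mild dichloroiodate attacks ortho to the free chelated 5-OH (C6) of the electron-rich ring A, CaCO3 takes up the HCl, and the mono-alkoxy ring B is too weakly activated to compete.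

Step 3
Reactants: 5 6-iodokaempferol 3,7,4'-tribenzyl ether; 6 2-methylbut-3-yn-2-ol
Product: 7 6-(3-hydroxy-3-methylbut-1-ynyl)kaempferol 3,7,4'-tribenzyl ether
Conditions: PdCl2(PPh3)2 (5 mol %), CuI (10 mol %), Et3N, DMF (degassed), 50 °C
Reagents that add atoms: 2-methylbut-3-yn-2-ol, C#CC(C)(C)O
Why: Sonogashira coupling (oxidative addition of zerovalent palladium into the C6–I bond, transmetalation from the copper acetylide, reductive elimination), with the chelated 5-OH too poor a nucleophile to close a furan ring at this temperature.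

Step 4
Reactants: 7 6-(3-hydroxy-3-methylbut-1-ynyl)kaempferol 3,7,4'-tribenzyl ether
Product: 9 6-(3-hydroxy-3-methylbutyl)kaempferol, via saturated tri-O-benzyl ether 8 (not isolated)
Conditions: H2 (1 atm), 10% Pd/C, THF/MeOH (1:1), rt
Reagents that add atoms: none
Why: Catalytic hydrogenation saturates the alkyne first and then hydrogenolyses the three benzyl aryl ethers, leaving the tetrasubstituted C2=C3 bond of the pyranone and the now homobenzylic tertiary alcohol untouched; no stereocentre is created.

**Compound list**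
1 | kaempferol, 3,5,7-trihydroxy-2-(4-hydroxyphenyl)-4H-chromen-4-one | O=c1c(O)c(-c2ccc(O)cc2)oc2cc(O)cc(O)c12 | starting material
2 | benzyl bromide | BrCc1ccccc1 | starting material
3 | kaempferol 3,7,4'-tribenzyl ether, 3,7-bis(benzyloxy)-2-[4-(benzyloxy)phenyl]-5-hydroxy-4H-chromen-4-one | O=c1c(OCc2ccccc2)c(-c2ccc(OCc3ccccc3)cc2)oc2cc(OCc3ccccc3)cc(O)c12 | intermediate
4 | benzyltrimethylammonium dichloroiodate | C[N+](C)(C)Cc1ccccc1.Cl[I-]Cl | starting material
5 | 6-iodokaempferol 3,7,4'-tribenzyl ether, 3,7-bis(benzyloxy)-2-[4-(benzyloxy)phenyl]-5-hydroxy-6-iodo-4H-chromen-4-one | O=c1c(OCc2ccccc2)c(-c2ccc(OCc3ccccc3)cc2)oc2cc(OCc3ccccc3)c(I)c(O)c12 | intermediate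
6 | 2-methylbut-3-yn-2-ol | C#CC(C)(C)O | starting material
7 | 3,7-bis(benzyloxy)-2-[4-(benzyloxy)phenyl]-5-hydroxy-6-(3-hydroxy-3-methylbut-1-yn-1-yl)-4H-chromen-4-one | CC(C)(O)C#Cc1c(OCc2ccccc2)cc2oc(-c3ccc(OCc4ccccc4)cc3)c(OCc3ccccc3)c(=O)c2c1O | intermediate
8 | 3,7-bis(benzyloxy)-2-[4-(benzyloxy)phenyl]-5-hydroxy-6-(3-hydroxy-3-methylbutyl)-4H-chromen-4-one | CC(C)(O)CCc1c(OCc2ccccc2)cc2oc(-c3ccc(OCc4ccccc4)cc3)c(OCc3ccccc3)c(=O)c2c1O | intermediate
9 | 6-(3-hydroxy-3-methylbutyl)kaempferol, 3,5,7-trihydroxy-6-(3-hydroxy-3-methylbutyl)-2-(4-hydroxyphenyl)-4H-chromen-4-one (achiral) | CC(C)(O)CCc1c(O)cc2oc(-c3ccc(O)cc3)c(O)c(=O)c2c1O | target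

**Count**
Total steps: 4. Longest linear sequence: 4 steps (1 → 3 → 5 → 7 → 9).

**Steps most likely to fail, with fallbacks**

Step 2 (regioselective iodination) is the main risk: the 8-iodo isomer or the 6,8-di-iodide may form. The fallback sets out from 3 and puts the carbon chain on C6 by a rearrangement that can reach no other position. The 5-OH is allylated (allyl bromide, K2CO3, DMF, 60 °C) to 5-O-allyl-3,7,4'-tri-O-benzylkaempferol F2. Heating (N,N-diethylaniline, 190 °C) brings about an aromatic Claisen rearrangement to the only free ortho position and gives 6-allyl-3,7,4'-tri-O-benzylkaempferol F3. Cross-metathesis with 2-methylbut-2-ene (second-generation Grubbs catalyst RuCl2(=CHPh)(SIMes)(PCy3), CH2Cl2, 40 °C) gives 6-prenyl-3,7,4'-tri-O-benzylkaempferol F4. Mukaiyama hydration (Co(acac)2, PhSiH3, O2, THF/i-PrOH, rt) then gives the Markovnikov tertiary alcohol, which is 8. The fallback comes back to the route at 8, which is debenzylated to 9 under the conditions of step 4.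

Step 3 (Sonogashira coupling) may be sluggish at the doubly ortho-substituted iodide, the ortho-alkynylphenol may cyclise to a furan-fused flavone, or the alkyne may homocouple. The fallback sets out from 5 and uses a Mizoroki–Heck reaction with 2-methylbut-3-en-2-ol (Pd(OAc)2, Bu4NCl, NaHCO3, DMF, 80 °C). This gives (E)-6-(3-hydroxy-3-methylbut-1-enyl)-3,7,4'-tri-O-benzylkaempferol F5, which has no alkynylphenol that could cyclise. F5 is kept away from acid (which would close a chromene) and is put under the conditions of step 4, where its alkene is saturated to 8; there the fallback comes back to the route and goes on to 9.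

Step 1 (selective tribenzylation) may give mixtures of di-, tri- and tetra-benzyl ethers. The fallback sets out from 1 and replaces selective protection by full protection and selective deprotection. Exhaustive benzylation (BnBr 6 equiv, K2CO3, DMF, 80 °C) gives kaempferol 3,5,7,4'-tetrabenzyl ether F1. BCl3 (1.1 equiv, CH2Cl2, −78 °C) then removes only the 5-O-benzyl group through a six-membered chelate with the C4 carbonyl, and the fallback comes back to the route at 3.

Further compounds
F1 | step 1 | kaempferol 3,5,7,4'-tetrabenzyl ether | O=c1c(OCc2ccccc2)c(-c2ccc(OCc3ccccc3)cc2)oc2cc(OCc3ccccc3)cc(OCc3ccccc3)c12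
F2 | step 2 | 5-O-allyl-3,7,4'-tri-O-benzylkaempferol | C=CCOc1cc(OCc2ccccc2)cc2oc(-c3ccc(OCc4ccccc4)cc3)c(OCc3ccccc3)c(=O)c12
F3 | step 2 | 6-allyl-3,7,4'-tri-O-benzylkaempferol | C=CCc1c(OCc2ccccc2)cc2oc(-c3ccc(OCc4ccccc4)cc3)c(OCc3ccccc3)c(=O)c2c1O
F4 | step 2 | 6-prenyl-3,7,4'-tri-O-benzylkaempferol | CC(C)=CCc1c(OCc2ccccc2)cc2oc(-c3ccc(OCc4ccccc4)cc3)c(OCc3ccccc3)c(=O)c2c1O
F5 | step 3 | (E)-6-(3-hydroxy-3-methylbut-1-enyl)-3,7,4'-tri-O-benzylkaempferol | CC(C)(O)/C=C/c1c(OCc2ccccc2)cc2oc(-c3ccc(OCc4ccccc4)cc3)c(OCc3ccccc3)c(=O)c2c1O
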